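**Plan**
Retrosynthesis cuts, in this order: the aryl O–CH3 bond, the C2′–C3′ bond of the C15 side chain, the lactone O2–C3 bond, and the bond from the benzylic carbon C4 to C3.
Forward: benzylic propargylation of 2-methoxy-6-methylbenzoic acid and desilylation give an achiral butynyl acid. The lactone, the only ring formed, then closes at O2–C3 to the 3-vinyl compound. The C13 (E)-alkenyl bromide from nonanal is joined through the vinyl group, and the methyl ether is removed last.
Enabling feature: in the isochromanone (C1 carbonyl, O2, C3, benzylic C4) the only stereocentre, C3, is the lactone carbinol carbon and its chain begins with two plain CH2 groups (C1′, C2′). C3 can therefore be made as a vinyl-bearing allylic ester carbon, and the vinyl group later becomes C1′–C2′.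
Stereochemistry: C3 comes from the chiral diphosphine in the ring closure; the (E)-alkene comes from the chair transition state of a Johnson–Claisen rearrangement.

Key step: step 3

The DIOP antipode that leads to the (S)-lactone is not assigned in advance. The sense of induction for this tethered acid has to be established on the first run, and both antipodes are equally available.

**Route**

Step 1
Reactants: 1 2-methoxy-6-methylbenzoic acid; 2 3-bromo-1-(trimethylsilyl)prop-1-yne
Product: 4 2-methoxy-6-[4-(trimethylsilyl)but-3-yn-1-yl]benzoic acid, via dilithio dianion 3 (not isolated)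
Conditions: LiN(iPr)2 (2.2 equiv), THF, –78 to 0 °C; 2 (1.1 equiv), –78 °C to rt; then 1 M HCl
Reagents that add atoms: none
Why: Lateral lithiation of the lithium carboxylate gives a benzylic dianion that is alkylated at carbon by SN2 displacement on the propargylic bromide, whose silyl cap blocks acetylide formation and SN2′ attack.

Step 2
Reactants: 4 2-methoxy-6-[4-(trimethylsilyl)but-3-yn-1-yl]benzoic acid
Product: 5 2-(but-3-yn-1-yl)-6-methoxybenzoic acid
Conditions: K2CO3 (3 equiv), MeOH, rt; then 1 M HCl
Reagents that add atoms: none
Why: Base-mediated protodesilylation of the alkynylsilane (methoxide attack at silicon) frees the terminal alkyne while the carboxylate is a spectator.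

Step 3
Reactants: 5 2-(but-3-yn-1-yl)-6-methoxybenzoic acid
Product: 7 (S)-8-methoxy-3-vinylisochroman-1-one, via allenyl acid 6 (not isolated)
Conditions: [Rh(cod)Cl]2 (2.5 mol%), DIOP (6 mol%, the enantiomer that gives the (S)-lactone), ClCH2CH2Cl (0.05 M), 70 °C
Reagents that add atoms: none
Why: O–H oxidative addition of the acid to the monovalent rhodium/DIOP complex gives a trivalent rhodium hydride, which hydrometalates the terminal alkyne, β-hydride eliminates to the allene 6, and then hydrometalates the allene at its central carbon to a π-allyl rhodium carboxylate; C–O reductive elimination at the substituted allyl terminus forms the O2–C3 bond and returns monovalent rhodium. The closest known reaction type is the rhodium/diphosphine-catalysed, branched-selective addition of carboxylic acids to terminal alkynes and allenes giving allylic esters, which has enantioselective and lactone-forming versions; here it is applied to a benzo-fused six-membered closure. The lactone ring closes by attack of the tethered carboxylate oxygen on the internal allyl carbon with the vinyl group left outside the ring, a 6-exo closure with respect to the allyl unit. The C3 stereocentre is set in this C–O bond-forming step by the C2-symmetric diphosphine, which differentiates the two faces of the allyl terminus (catalyst control, since the substrate has no stereocentre). The step needs branched-over-linear regioselectivity and facial selectivity: the branched path gives the six-membered ring whereas the linear path would require an eight-membered lactone, the homopropargylic tether makes direct carboxylate addition to the alkyne (a seven-membered enol lactone) uncompetitive, the substrate carries no other alkene, and moderate dilution should suppress intermolecular esterification.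

Step 4
Reactants: 8 nonanal; 9 vinylmagnesium bromide
Product: 10 rac-undec-1-en-3-ol
Conditions: CH2=CHMgBr (1.2 equiv), THF, 0 °C; then aq. NH4Cl
Reagents that add atoms: none
Why: Grignard 1,2-addition to the aldehyde gives the secondary allylic alcohol; its configuration is irrelevant because the carbinol centre becomes an alkene carbon in step 5.

Step 5
Reactants: 10 rac-undec-1-en-3-ol; 11 triethyl orthoacetate
Product: 13 ethyl (E)-tridec-4-enoate, via ketene acetal 12 (not isolated)
Conditions: MeC(OEt)3 (5 equiv), EtCO2H (5 mol%), 140 °C, EtOH distilled off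
Reagents that add atoms: none
Why: Johnson–Claisen rearrangement: acid-catalysed exchange gives the mixed ketene acetal, whose chair-like [3,3] shift with the octyl group equatorial should give the γ,δ-unsaturated ester as the (E)-alkene.

Step 6
Reactants: 13 ethyl (E)-tridec-4-enoate
Product: 14 (E)-tridec-4-en-1-ol
Conditions: LiAlH4 (0.6 equiv), Et2O, 0 °C; then H2O
Reagents that add atoms: none
Why: Hydride reduction of the ester to the primary alcohol; the isolated alkene is inert to LiAlH4.

Step 7
Reactants: 14 (E)-tridec-4-en-1-ol
Product: 15 (E)-1-bromotridec-4-ene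
Conditions: CBr4 (1.2 equiv), PPh3 (1.25 equiv), CH2Cl2, 0 °C
Reagents that add atoms: carbon tetrabromide, BrC(Br)(Br)Br
Why: Appel bromination replaces the primary hydroxyl by SN2 displacement of the oxyphosphonium group under neutral conditions that leave the alkene geometry untouched.

Step 8
Reactants: 7 (S)-8-methoxy-3-vinylisochroman-1-one; 15 (E)-1-bromotridec-4-ene
Product: 17 (R)-8-methoxy-3-[(E)-pentadec-6-en-1-yl]isochroman-1-one, via alkylborane 16 (not isolated)
Conditions: 7 (1.2 equiv), 9-BBN (1.2 equiv), THF, 0 °C to rt; then 15 (1.0 equiv), Pd(OAc)2 (4 mol%), PCy3 (8 mol%), K3PO4·H2O (1.3 equiv), THF, rt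
Reagents that add atoms: none
Why: Anti-Markovnikov hydroboration of the vinyl group with 9-BBN, then B-alkyl Suzuki–Miyaura coupling with the primary alkyl bromide, in which the bulky electron-rich phosphine speeds oxidative addition of the C(sp3)–Br bond and curbs β-hydride elimination; C3 is not touched and only its descriptor changes from S to R because the saturated chain now ranks below C4.

Step 9
Reactants: 17 (R)-8-methoxy-3-[(E)-pentadec-6-en-1-yl]isochroman-1-one
Product: 18 (R)-8-hydroxy-3-[(E)-pentadec-6-en-1-yl]isochroman-1-one
Conditions: BCl3 (1 M in CH2Cl2, 2.5 equiv), CH2Cl2, –78 to 0 °C; then H2O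
Reagents that add atoms: none
Why: Lewis-acid demethylation: BCl3 chelated between the lactone carbonyl and the peri methoxy oxygen cleaves that aryl methyl ether selectively at low temperature, leaving the lactone, the alkene and C3 unchanged.

**Compound list**

1 | 2-methoxy-6-methylbenzoic acid | COc1cccc(C)c1C(=O)O | starting material
2 | 3-bromo-1-(trimethylsilyl)prop-1-yne | C[Si](C)(C)C#CCBr | starting material
3 | lithium 2-(lithiomethyl)-6-methoxybenzoate (dilithio dianion) | [Li]Cc1cccc(OC)c1C(=O)O[Li] | intermediate
4 | 2-methoxy-6-[4-(trimethylsilyl)but-3-yn-1-yl]benzoic acid | COc1cccc(CCC#C[Si](C)(C)C)c1C(=O)O | intermediate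
5 | 2-(but-3-yn-1-yl)-6-methoxybenzoic acid | COc1cccc(CCC#C)c1C(=O)O | intermediate
6 | 2-(buta-2,3-dien-1-yl)-6-methoxybenzoic acid | COc1cccc(CC=C=C)c1C(=O)O | intermediate
7 | (S)-8-methoxy-3-vinylisochroman-1-one | C=C[C@@H]1Cc2cccc(OC)c2C(=O)O1 | intermediate
8 | nonanal | CCCCCCCCC=O | starting material
9 | vinylmagnesium bromide | C=C[Mg]Br | starting material
10 | rac-undec-1-en-3-ol | CCCCCCCCC(O)C=C | intermediate
11 | triethyl orthoacetate | CCOC(C)(OCC)OCC | starting material
12 | 1-ethoxy-1-(undec-1-en-3-yloxy)ethene (ketene acetal) | C=C(OCC)OC(C=C)CCCCCCCC | intermediate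
13 | ethyl (E)-tridec-4-enoate | CCCCCCCC/C=C/CCC(=O)OCC | intermediate
14 | (E)-tridec-4-en-1-ol | CCCCCCCC/C=C/CCCO | intermediate
15 | (E)-1-bromotridec-4-ene | CCCCCCCC/C=C/CCCBr | intermediate
16 | (R)-3-[2-(9-borabicyclo[3.3.1]nonan-9-yl)ethyl]-8-methoxyisochroman-1-one | C(C[C@@H]1Cc2cccc(OC)c2C(=O)O1)B1C2CCCC1CCC2 | intermediate
17 | (R)-8-methoxy-3-[(E)-pentadec-6-en-1-yl]isochroman-1-one | CCCCCCCC/C=C/CCCCC[C@@H]1Cc2cccc(OC)c2C(=O)O1 | intermediate
18 | (R)-8-hydroxy-3-[(E)-pentadec-6-en-1-yl]isochroman-1-one | CCCCCCCC/C=C/CCCCC[C@@H]1Cc2cccc(O)c2C(=O)O1 | target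

**Step count**
Total: 9 steps.
Longest linear sequence: 6 steps (nonanal through steps 4, 5, 6, 7, 8, 9); the aromatic branch from 1 is 5 steps (1, 2, 3, 8, 9).

**Steps most likely to fail**

Step 3. The allyl rhodium intermediate may lose a benzylic β-hydride to give a conjugated aryl diene, intermolecular esterification may compete with ring closure, and DIOP may discriminate the allyl faces poorly in a benzo-fused closure that has not been run before. The fallback sets out from 1 and comes back at 7; C3 is made racemic and resolved. Dianion 3, made from 1 as in step 1, is added 1,2 to acrolein at –78 °C and the hydroxy acid is lactonised on acidification to rac-8-methoxy-3-vinylisochroman-1-one F1. Aminolysis with pyrrolidine and AlMe3 in CH2Cl2 opens the lactone to rac-[2-(2-hydroxybut-3-en-1-yl)-6-methoxyphenyl](pyrrolidin-1-yl)methanone F2. Sharpless kinetic resolution (Ti(OiPr)4, D-(–)-diisopropyl tartrate, t-BuOOH about 0.6 equiv, 4 Å sieves, CH2Cl2, –20 °C) should leave (S)-[2-(2-hydroxybut-3-en-1-yl)-6-methoxyphenyl](pyrrolidin-1-yl)methanone F3. The (R)-alcohol is consumed as the erythro epoxy alcohol [2-[(2R)-2-hydroxy-2-[(2S)-oxiran-2-yl]ethyl]-6-methoxyphenyl](pyrrolidin-1-yl)methanone F4, which is removed by chromatography. Heating F3 with TsOH in toluene closes the lactone with loss of pyrrolidine and gives 7. At most half of the material is carried through.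

Step 8. Transmetalation of the alkylborane may be slow, the alkylpalladium bromide may undergo β-hydride elimination, residual borane may add to the internal alkene of 15, and the phosphate base may open the lactone. The fallback sets out from 7 and 15 and comes back at 17; the polarity of the sp3–sp3 coupling is reversed. Compound 7 is hydroborated as before to 16 and oxidised with NaBO3·4H2O to (S)-3-(2-hydroxyethyl)-8-methoxyisochroman-1-one F5 (same spatial arrangement, descriptor S because the oxygenated chain outranks C4). I2, PPh3 and imidazole in CH2Cl2 convert F5 into (S)-3-(2-iodoethyl)-8-methoxyisochroman-1-one F6. Bromide 15 is converted with Zn dust (I2 cat., DMA, 80 °C) into (E)-tridec-4-en-1-ylzinc bromide F7. Alkyl–alkyl Negishi coupling of F6 with F7 (Pd2(dba)3, tricyclopentylphosphine, N-methylimidazole, THF/NMP, 80 °C) should give 17.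

Step 1. Lateral metalation of the dianion may be incomplete, the product may be alkylated a second time, and the benzylic anion may attack the alkyne terminus. The fallback sets out from 1 and comes back at 4; the carboxyl group is masked so that a single benzylic anion is alkylated. Acid 1 is esterified with Boc2O, DMAP and t-BuOH to tert-butyl 2-methoxy-6-methylbenzoate F8. Deprotonation with LiN(iPr)2 in THF at –78 °C and alkylation with 2 give tert-butyl 2-methoxy-6-[4-(trimethylsilyl)but-3-yn-1-yl]benzoate F9. Cleavage of the ester with CF3CO2H in CH2Cl2 at rt returns 4.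

**Further compounds**

F1 | step 3 | rac-8-methoxy-3-vinylisochroman-1-one | C=CC1Cc2cccc(OC)c2C(=O)O1
F2 | step 3 | rac-[2-(2-hydroxybut-3-en-1-yl)-6-methoxyphenyl](pyrrolidin-1-yl)methanone | C=CC(O)Cc1cccc(OC)c1C(=O)N1CCCC1
F3 | step 3 | (S)-[2-(2-hydroxybut-3-en-1-yl)-6-methoxyphenyl](pyrrolidin-1-yl)methanone | C=C[C@@H](O)Cc1cccc(OC)c1C(=O)N1CCCC1
F4 | step 3 | [2-[(2R)-2-hydroxy-2-[(2S)-oxiran-2-yl]ethyl]-6-methoxyphenyl](pyrrolidin-1-yl)methanone | COc1cccc(C[C@@H](O)[C@@H]2CO2)c1C(=O)N1CCCC1
F5 | step 8 | (S)-3-(2-hydroxyethyl)-8-methoxyisochroman-1-one | OCC[C@@H]1Cc2cccc(OC)c2C(=O)O1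
F6 | step 8 | (S)-3-(2-iodoethyl)-8-methoxyisochroman-1-one | ICC[C@@H]1Cc2cccc(OC)c2C(=O)O1
F7 | step 8 | (E)-tridec-4-en-1-ylzinc bromide | CCCCCCCC/C=C/CCC[Zn]Br
F8 | step 1 | tert-butyl 2-methoxy-6-methylbenzoate | COc1cccc(C)c1C(=O)OC(C)(C)C
F9 | step 1 | tert-butyl 2-methoxy-6-[4-(trimethylsilyl)but-3-yn-1-yl]benzoate | COc1cccc(CCC#C[Si](C)(C)C)c1C(=O)OC(C)(C)C
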